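(The numbers in the tables were computed with made-up constants; noise was put on by code.)

The dusk and summer runs both stood near the same fraction of their charge after 40.0 min, 20.0% and 20.3%, although summer held more starting material than dusk. Because the fraction holds while the charge moves, the passage of reagent from the second phase is taken as the rate-limiting step.

| flask | starting material | reagent in the second phase | protic impurity | remark | time | volume of the second phase over the first |
|---|---|---|---|---|---|---|
| dusk | 22 mM | 1.05 equiv | 16 mM | run made earlier |  |  |
| summer | 35 mM | 1.05 equiv | 16 mM | run made earlier |  |  |
| flask | 16 mM | 1.05 equiv | 16.0 mM |  | 30 min | 1.0 |

- dusk (time / min: target / %): 5.00: 2.3; 12.0: 5.3; 25.0: 13.9; 40.0: 20.0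
- summer (time / min: target / %): 3.00: 0.5; 6.00: 3.9; 15.0: 9.5; 40.0: 20.3

(each reading ± 0.5 percentage points)

- in the second phase: reagent in the second phase; everything else is in the first
- charges count per volume of the first phase; a concentration in a rate is the amount of a species over the volume of its own phase; every rate counts per litre of the first phase
- the earlier runs hold the two phases in the same ratio of volumes as the flask asked about

- south-east: doubling the transfer coefficient of the reagent in the second phase, all else as stated
- north-west: doubling the amount of reagent in the second phase, all else as stated

- target at 30 min, in percent of the starting material charged
- the change that raises the amount of target at 30 min, in percent of the starting material charged most ("none" if none brings more than 2 percentage points) (south-east / north-west / none)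
- amount of target at 30 min, in percent of the starting material charged, after north-west

The mean of those readings over that time is 0.00504 /min, the capture pace: the fraction of the charge that becomes target per minute at the recipe's equivalents. It is a reading, with a scatter of 0.5 percentage points on each point. The flask has the same equivalents and phase ratio, so this reckoning carries the pace over:

target at 30 min = pace × time = 15.1%

twice the reagent in the second phase = twice the pace × time = 30.2%

At the bench, leave the phase volumes alone, since the pace was read at this ratio.

The forecast says 12.5% (10.5% to 14.5%), picks north-west, and gives 25% after it (21% to 29.5%), on the ground that “Doubling the reagent doubles the flux without extra depletion”. Both its numbers stand below this reckoning.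

The flask gives 14.6%. North-west gains 10 points and reaches 24.8%, while south-east gains 8.4 points, so the choice is north-west.

    reagent in the reaction phase ⇌ reagent in the second phase, rate k1*([reagent in the reaction phase] - [reagent in the second phase]/K1) per volume of the first phase (partition coefficient = 0.960, kL = 0.00710 /min)
    starting material + reagent in the reaction phase → target (k = 18.0 /M/min)
    reagent in the reaction phase + target → over-reacted product (k = 9.90 /M/min)
    starting material + protic impurity → quenched substrate (k = 1.40 /M/min)

The pace belongs to this reckoning, not to the forecast, and a run tests it at a lower charge. The neighbour charged with 4.0 mM keeps the equivalents and the time, so the pace again reckons 15.1%. That neighbour ends lower than the reckoning, with 8.54% target, 44.7% quenched substrate and 46.4% starting material left.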